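The constants used here are invented, and the outcome is calculated.

**The leftover.** The substrate left over at the stop tells me how far a flask has run, so I reckon that first, for ochre.

    substrate + coupling partner ⇌ adduct (K1 = 3.6 L mol⁻¹, k1 = 0.43 L mol⁻¹ s⁻¹, Ea1 = 67.0 kJ mol⁻¹, ΔH1 = −24.0 kJ mol⁻¹)
    adduct → target (k2 = 0.0029 s⁻¹, Ea2 = 90.0 kJ mol⁻¹)
    target ⇌ isomer of the product (K3 = 0.90, k3 = 0.0028 s⁻¹, Ea3 = 80.0 kJ mol⁻¹, ΔH3 = 24.0 kJ mol⁻¹)
    substrate → decomposition product (k4 = 2.3 × 10⁻⁶ s⁻¹, Ea4 = 101 kJ mol⁻¹)
    (constants at 40 °C)

the same everywhere: substrate 0.010 M; coupling partner 2.00 equiv; time 2.5 min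

|  | temperature |
|---|---|
| ochre | 100 °C |
| grey | 130 °C |
| red | 40 °C |
| green | 70 °C |

1. the flask with the highest amount of target, in percent of the substrate charged ("all alike" if they lie within 1.5 percentage points) (ochre / grey / red / green / all alike)
2. final target, as a percentage of the substrate charged, in ochre
3. final target, as a percentage of the substrate charged, in grey
4. final target, as a percentage of the substrate charged, in red
5. final target, as a percentage of the substrate charged, in green

**Through-constant.** In ochre the return of the adduct to substrate and coupling partner runs at 32.9 s⁻¹, much faster than its onward step at 0.752 s⁻¹, so I hold the first step at equilibrium. Substrate then leaves by a pseudo-first-order route. Its constant is the rate constant of the second step times the equilibrium constant of the first times the charged [coupling partner], which is 0.0125 min⁻¹ at 40 °C. Its barrier is the activation energy of the second step plus the enthalpy of the first, 66.0 kJ mol⁻¹. This through-constant is 0.738 min⁻¹ in ochre.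

**The slowing.** Unslowed, that rate would pass 1.84 charges through ochre by the stop. But the rate falls with [substrate] and with [coupling partner] together. With a fraction 0.5 of the substrate gone, the factors are 0.5 and 0.750, so the rate stands at 0.375 of its start. Accumulated, this slowing leaves 24.8 % of the substrate. Decomposition runs at 0.0706 min⁻¹, so the route keeps about 91.3 % of what goes. Isomerisation runs at 23.5 min⁻¹, so I give target its equilibrium share, 20.2 %. My figure for ochre is 13.8 %.

**The forecast.** It names ochre: ochre 14.5 %, grey 9.6 %, green 9.2 %, red 2.3 %. Of ochre it says "Target is about one-fifth of that". Its ochre value stands above mine.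

**The result.** The simulation also gives ochre: ochre 14.4 %, grey 9.65 %, green 8.77 %, red 2.19 %.

**What turns it.** The forecast is right, and a longer time turns it. In green the through-constant is 0.115 min⁻¹, smaller than in ochre, so at the stop its product with the time is 0.287 against 1.84 in ochre. Grey ends low mainly because isomerisation carries target off: with that step struck out both ways, grey holds 77.7 % of target instead of 9.65 %. After 25.0 min, green holds 27.7 % of target and ochre 17.8 %, so the lead has passed to green.

**Second flask.** For a flask like red kept at 65 °C, the through-constant is 0.0816 min⁻¹, and the same slowing leaves 82.3 % of the substrate. The simulation of that flask leaves 80.4 %, with target at 7.46 %.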